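**Retrosynthetic overview**

1. Kuwanon B is reached from the bromo tris(allyl ether) 16 by one palladium/formate operation that removes the three O-allyl groups and the bromine at C5', which serves as a temporary blocking group.
2. Ring D (the 2,2-dimethyl-2H-pyran fused to ring B) is disconnected at C3'–CH= and O4'–CMe2 to flavone phenol 13 and 3-methylbut-2-enal. The enabling feature is that the pyran oxygen sits on C4' next to the fusion carbon C3', so ring D is the electrocyclized form of the 1-oxatriene O=C4'–C3'=CH–CH=CMe2, an ortho-quinone methide of the 4'-phenol.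
3. In 13 the 4'-OH is the only free phenol (O2', O5 and O7 are allyl ethers) and bromine occupies C5', so C3' is the only carbon that can be attacked and O4' the only oxygen that can close.
4. 13 comes from the 2-prenyl 1,3-diketone 12 (C-prenylation of Baker–Venkataraman diketone 10), assembled from phloroacetophenone (ring A) and methyl 5-bromo-2,4-dihydroxybenzoate (ring B).
5. Ring order: rings A and B are bought, pyranone ring C is closed in step 8, ring D is closed last in step 9.

Key step: step 9

Remark: flavone locants are used (rings A and C: positions 2 to 8; ring B: 1' to 6'; ring D is the dimethylpyran); methyl 5-bromo-2,4-dihydroxybenzoate is taken as a commercial compound, and the target has no stereocentre.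

**Route**

Step 1
Reactants: 1 1-(2,4,6-trihydroxyphenyl)ethanone; 2 allyl bromide
Product: 3 1-[2-hydroxy-4,6-bis(prop-2-enyloxy)phenyl]ethanone
Conditions: allyl bromide (2.1 equiv), K2CO3 (2.2 equiv), acetone, reflux
Reagents that add atoms: allyl bromide (C=CCBr)
Why: Williamson etherification should alkylate the two non-chelated phenols, while the hydroxyl hydrogen-bonded to the acetyl carbonyl is too weakly nucleophilic under K2CO3 and stays free for the later ester formation.

Step 2
Reactants: 4 methyl 5-bromo-2,4-dihydroxybenzoate; 5 chloromethyl methyl ether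
Product: 6 methyl 5-bromo-2-hydroxy-4-(methoxymethoxy)benzoate
Conditions: MOMCl (1.1 equiv), K2CO3, acetone, 0 °C to rt
Reagents that add atoms: chloromethyl methyl ether (COCCl)
Why: Williamson-type O-alkylation should be selective for the 4-OH, the more acidic and unchelated phenol, because the 2-OH is held in a hydrogen bond to the ester carbonyl.

Step 3
Reactants: 6 methyl 5-bromo-2-hydroxy-4-(methoxymethoxy)benzoate; 2 allyl bromide
Product: 7 methyl 5-bromo-4-(methoxymethoxy)-2-(prop-2-enyloxy)benzoate
Conditions: allyl bromide (1.5 equiv), K2CO3, DMF, 60 °C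
Reagents that add atoms: allyl bromide (C=CCBr)
Why: Williamson etherification of the remaining salicylate hydroxyl under more forcing conditions should install the allyl ether that later keeps O2' out of both ring closures.

Step 4
Reactants: 7 methyl 5-bromo-4-(methoxymethoxy)-2-(prop-2-enyloxy)benzoate
Product: 8 5-bromo-4-(methoxymethoxy)-2-(prop-2-enyloxy)benzoic acid
Conditions: LiOH·H2O, THF/MeOH/H2O, 50 °C; then 1 M HCl to pH 4, 0 °C
Reagents that add atoms: lithium hydroxide ([Li+].[OH-])
Why: Saponification of the methyl ester should leave the allyl ether, the aryl bromide and the base-stable methoxymethyl acetal untouched, and the cold, mild acidification preserves the acetal.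

Step 5
Reactants: 3 1-[2-hydroxy-4,6-bis(prop-2-enyloxy)phenyl]ethanone; 8 5-bromo-4-(methoxymethoxy)-2-(prop-2-enyloxy)benzoic acid
Product: 9 2-acetyl-3,5-bis(prop-2-enyloxy)phenyl 5-bromo-4-(methoxymethoxy)-2-(prop-2-enyloxy)benzoate
Conditions: EDC·HCl, DMAP (cat.), CH2Cl2, rt
Reagents that add atoms: none
Why: Steglich esterification (carbodiimide activation with DMAP acyl transfer) should acylate the chelated phenol of 3 under neutral conditions that spare the acetal, giving the Baker–Venkataraman substrate.

Step 6
Reactants: 9 2-acetyl-3,5-bis(prop-2-enyloxy)phenyl 5-bromo-4-(methoxymethoxy)-2-(prop-2-enyloxy)benzoate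
Product: 10 1-[5-bromo-4-(methoxymethoxy)-2-(prop-2-enyloxy)phenyl]-3-[2-hydroxy-4,6-bis(prop-2-enyloxy)phenyl]propane-1,3-dione
Conditions: LiN(SiMe3)2 (3 equiv), THF, −78 to 0 °C; AcOH quench
Reagents that add atoms: none
Why: In the Baker–Venkataraman rearrangement the lithium enolate of the acetyl group attacks the neighbouring aryl ester intramolecularly, so the aroyl group should migrate from oxygen to carbon and give the 1,3-diketone with the chelated phenol set free.

Step 7
Reactants: 10 1-[5-bromo-4-(methoxymethoxy)-2-(prop-2-enyloxy)phenyl]-3-[2-hydroxy-4,6-bis(prop-2-enyloxy)phenyl]propane-1,3-dione; 11 1-bromo-3-methylbut-2-ene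
Product: 12 racemic 1-[5-bromo-4-(methoxymethoxy)-2-(prop-2-enyloxy)phenyl]-3-[2-hydroxy-4,6-bis(prop-2-enyloxy)phenyl]-2-(3-methylbut-2-enyl)propane-1,3-dione
Conditions: prenyl bromide (1.1 equiv), K2CO3 (1.2 equiv), acetone, rt to 40 °C
Reagents that add atoms: 1-bromo-3-methylbut-2-ene (CC(C)=CCBr)
Why: C-alkylation of the soft 1,3-diketone enolate by the allylic bromide should be preferred over alkylation of the less acidic chelated phenol; the new stereocentre is formed racemic, is enolisable and is removed in step 8.

Step 8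
Reactants: 12 racemic 1-[5-bromo-4-(methoxymethoxy)-2-(prop-2-enyloxy)phenyl]-3-[2-hydroxy-4,6-bis(prop-2-enyloxy)phenyl]-2-(3-methylbut-2-enyl)propane-1,3-dione
Product: 13 2-[5-bromo-4-hydroxy-2-(prop-2-enyloxy)phenyl]-3-(3-methylbut-2-enyl)-5,7-bis(prop-2-enyloxy)chromen-4-one
Conditions: 3 M aq. HCl, MeOH/THF, 50 °C
Reagents that add atoms: none
Why: Acid-catalysed cyclodehydration of the 2-hydroxyaryl 1,3-diketone (hemiketal formation by the ring A phenol at the ring B carbonyl, then loss of water) should close pyranone ring C while the same acid cleaves the methoxymethyl acetal to unveil the 4'-phenol; allyl ethers and aryl bromide are acid-stable, and closure through O2' is excluded because it is an ether.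

Step 9
Reactants: 13 2-[5-bromo-4-hydroxy-2-(prop-2-enyloxy)phenyl]-3-(3-methylbut-2-enyl)-5,7-bis(prop-2-enyloxy)chromen-4-one; 14 3-methylbut-2-enal
Product: 16 2-[8-bromo-2,2-dimethyl-5-(prop-2-enyloxy)-2H-chromen-6-yl]-3-(3-methylbut-2-enyl)-5,7-bis(prop-2-enyloxy)chromen-4-one, via ortho-quinone methide 15 (not isolated)
Conditions: 3-methylbut-2-enal (3 equiv), ethylenediammonium diacetate (20 mol%), toluene, 110 °C (sealed tube)
Reagents that add atoms: 3-methylbut-2-enal (CC(C)=CC=O)
Why: Ethylenediammonium diacetate turns the aldehyde into an iminium ion, C3' of 13 (ortho to the free 4'-OH and activated by O2' and O4') adds to it in a Knoevenagel-type condensation, and loss of water and amine gives the (Z)-ortho-quinone methide 15, a 1-oxatriene O=C4'–C3'=CH–CH=CMe2, which closes thermally by disrotatory oxa-6π electrocyclization and so restores the aromaticity of ring B. The closest known reaction type is the amine-catalysed formal [3+3] chromenylation of phenols, resorcinols and hydroxycoumarins with α,β-unsaturated aldehydes. Ring D, the only ring closed, is formed by intermolecular C3'–C bond formation followed by six-electron electrocyclic O4'–CMe2 bond formation. No stereocentre is created, since the new sp3 carbon carries two methyl groups. The step needs selectivity for ring B over ring A, for C3' over C5' and for O4' over O2': ring A has no free hydroxyl and cannot form a quinone methide, O2' is an allyl ether and C5' carries bromine, so the 4'-OH is the only phenol and C3' its only unsubstituted ortho carbon. Allyl ethers, the prenyl group and the aryl bromide should be inert at 110 °C under these nearly neutral conditions.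

Step 10
Reactants: 16 2-[8-bromo-2,2-dimethyl-5-(prop-2-enyloxy)-2H-chromen-6-yl]-3-(3-methylbut-2-enyl)-5,7-bis(prop-2-enyloxy)chromen-4-one
Product: 17 Kuwanon B
Conditions: Pd(PPh3)4 (10 mol%), HCO2H (12 equiv), Et3N (15 equiv), DMF, 25 °C then 90 °C
Reagents that add atoms: none
Why: Zerovalent palladium should ionize the three allyl aryl ethers to π-allyl complexes and insert into the C5'–Br bond, and formate delivers hydride to both (Tsuji-type formate hydrogenolysis of allyl ethers and palladium-catalysed hydrodehalogenation), so the phenols and the C5'–H are released without acid and the prenyl group and chromene are spared.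

**Compound list**

1 | 1-(2,4,6-trihydroxyphenyl)ethanone (phloroacetophenone) | CC(=O)c1c(O)cc(O)cc1O | starting material
2 | allyl bromide (3-bromoprop-1-ene) | C=CCBr | starting material
3 | 1-[2-hydroxy-4,6-bis(prop-2-enyloxy)phenyl]ethanone | CC(=O)c1c(O)cc(OCC=C)cc1OCC=C | intermediate
4 | methyl 5-bromo-2,4-dihydroxybenzoate | COC(=O)c1cc(Br)c(O)cc1O | starting material
5 | chloromethyl methyl ether | COCCl | starting material
6 | methyl 5-bromo-2-hydroxy-4-(methoxymethoxy)benzoate | COC(=O)c1cc(Br)c(OCOC)cc1O | intermediate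
7 | methyl 5-bromo-4-(methoxymethoxy)-2-(prop-2-enyloxy)benzoate | COC(=O)c1cc(Br)c(OCOC)cc1OCC=C | intermediate
8 | 5-bromo-4-(methoxymethoxy)-2-(prop-2-enyloxy)benzoic acid | OC(=O)c1cc(Br)c(OCOC)cc1OCC=C | intermediate
9 | 2-acetyl-3,5-bis(prop-2-enyloxy)phenyl 5-bromo-4-(methoxymethoxy)-2-(prop-2-enyloxy)benzoate | CC(=O)c1c(OC(=O)c2cc(Br)c(OCOC)cc2OCC=C)cc(OCC=C)cc1OCC=C | intermediate
10 | 1-[5-bromo-4-(methoxymethoxy)-2-(prop-2-enyloxy)phenyl]-3-[2-hydroxy-4,6-bis(prop-2-enyloxy)phenyl]propane-1,3-dione | O=C(CC(=O)c1cc(Br)c(OCOC)cc1OCC=C)c1c(O)cc(OCC=C)cc1OCC=C | intermediate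
11 | 1-bromo-3-methylbut-2-ene (prenyl bromide) | CC(C)=CCBr | starting material
12 | racemic 1-[5-bromo-4-(methoxymethoxy)-2-(prop-2-enyloxy)phenyl]-3-[2-hydroxy-4,6-bis(prop-2-enyloxy)phenyl]-2-(3-methylbut-2-enyl)propane-1,3-dione | O=C(C(CC=C(C)C)C(=O)c1cc(Br)c(OCOC)cc1OCC=C)c1c(O)cc(OCC=C)cc1OCC=C | intermediate
13 | 2-[5-bromo-4-hydroxy-2-(prop-2-enyloxy)phenyl]-3-(3-methylbut-2-enyl)-5,7-bis(prop-2-enyloxy)chromen-4-one | CC(C)=CCc1c(-c2cc(Br)c(O)cc2OCC=C)oc2cc(OCC=C)cc(OCC=C)c2c1=O | intermediate
14 | 3-methylbut-2-enal | CC(C)=CC=O | starting material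
15 | (Z)-2-[5-bromo-3-(3-methylbut-2-enylidene)-4-oxo-2-(prop-2-enyloxy)cyclohexa-1,5-dien-1-yl]-3-(3-methylbut-2-enyl)-5,7-bis(prop-2-enyloxy)chromen-4-one (ortho-quinone methide, dienyl arm on the side of the C4' carbonyl) | CC(C)=CCc1c(C2=C(OCC=C)/C(=C/C=C(C)C)C(=O)C(Br)=C2)oc2cc(OCC=C)cc(OCC=C)c2c1=O | intermediate
16 | 2-[8-bromo-2,2-dimethyl-5-(prop-2-enyloxy)-2H-chromen-6-yl]-3-(3-methylbut-2-enyl)-5,7-bis(prop-2-enyloxy)chromen-4-one | CC(C)=CCc1c(-c2cc(Br)c3c(c2OCC=C)C=CC(C)(C)O3)oc2cc(OCC=C)cc(OCC=C)c2c1=O | intermediate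
17 | Kuwanon B, 5,7-dihydroxy-2-(5-hydroxy-2,2-dimethyl-2H-chromen-6-yl)-3-(3-methylbut-2-enyl)chromen-4-one (achiral) | CC(C)=CCc1c(-c2ccc3c(c2O)C=CC(C)(C)O3)oc2cc(O)cc(O)c2c1=O | target

**Step count and risks**

Total step count: 10. Longest linear sequence: 9 steps (from 4 through steps 2, 3, 4, 5, 6, 7, 8, 9 and 10).

Step 9. Carbon–carbon bond formation at C3', a carbon flanked by two oxygen substituents on an electron-poor bromophenol, may be slower than self-condensation of the aldehyde, and prolonged heating could start Claisen rearrangement of the allyl ethers. The fallback forms the oxygen–carbon bond first and the carbon–carbon bond intramolecularly. It sets out from 13: O-alkylation of the 4'-phenol with 3-chloro-3-methylbut-1-yne (K2CO3, KI, CuI cat., acetone, 55 °C) should give the aryl propargyl ether 2-[5-bromo-4-(2-methylbut-3-yn-2-yloxy)-2-(prop-2-enyloxy)phenyl]-3-(3-methylbut-2-enyl)-5,7-bis(prop-2-enyloxy)chromen-4-one F1. Heating F1 in N,N-diethylaniline at 130 °C should bring about the aryl propargyl ether Claisen rearrangement to C3' (C5' is blocked), hydrogen shift and the same oxa-6π closure through 15, and the sequence comes back to the route at 16.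

Step 10. The palladium hydride may reductively open the tertiary allylic aryl ether of ring D, the π-allyl complex may C-allylate the electron-rich ring A, or oxidative addition into the electron-rich C–Br bond may stall once the phenols are free. The fallback separates the two events and avoids a hydride in the presence of palladium. It sets out from 16: radical chain hydrodebromination (Bu3SnH, AIBN cat., toluene, 80 °C) should give 2-[2,2-dimethyl-5-(prop-2-enyloxy)-2H-chromen-6-yl]-3-(3-methylbut-2-enyl)-5,7-bis(prop-2-enyloxy)chromen-4-one F2. Deallylation of F2 with Pd(PPh3)4 (5 mol%) and morpholine in THF at 25 °C, where the allyl groups are transferred to the amine, comes back to the route at 17.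

Step 7. O-alkylation of the diketone enolate or of the chelated phenol, or double alkylation, may compete with the wanted C-alkylation. The fallback installs the prenyl group before the diketone exists. It sets out from 3: dianion formation with LiN(iPr)2 (2.2 equiv, THF, −78 °C) and alkylation with 11 should give 1-[2-hydroxy-4,6-bis(prop-2-enyloxy)phenyl]-5-methylhex-4-en-1-one F3. Steglich esterification of F3 with 8 (EDC·HCl, DMAP, CH2Cl2) should give 2-(5-methylhex-4-enoyl)-3,5-bis(prop-2-enyloxy)phenyl 5-bromo-4-(methoxymethoxy)-2-(prop-2-enyloxy)benzoate F4, and Baker–Venkataraman rearrangement of F4 (LiN(SiMe3)2, THF) comes back to the route at 12.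

Further compounds
F1 | step 9 | 2-[5-bromo-4-(2-methylbut-3-yn-2-yloxy)-2-(prop-2-enyloxy)phenyl]-3-(3-methylbut-2-enyl)-5,7-bis(prop-2-enyloxy)chromen-4-one | CC(C)=CCc1c(-c2cc(Br)c(OC(C)(C)C#C)cc2OCC=C)oc2cc(OCC=C)cc(OCC=C)c2c1=O
F2 | step 10 | 2-[2,2-dimethyl-5-(prop-2-enyloxy)-2H-chromen-6-yl]-3-(3-methylbut-2-enyl)-5,7-bis(prop-2-enyloxy)chromen-4-one | CC(C)=CCc1c(-c2ccc3c(c2OCC=C)C=CC(C)(C)O3)oc2cc(OCC=C)cc(OCC=C)c2c1=O
F3 | step 7 | 1-[2-hydroxy-4,6-bis(prop-2-enyloxy)phenyl]-5-methylhex-4-en-1-one | CC(C)=CCCC(=O)c1c(O)cc(OCC=C)cc1OCC=C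
F4 | step 7 | 2-(5-methylhex-4-enoyl)-3,5-bis(prop-2-enyloxy)phenyl 5-bromo-4-(methoxymethoxy)-2-(prop-2-enyloxy)benzoate | CC(C)=CCCC(=O)c1c(OC(=O)c2cc(Br)c(OCOC)cc2OCC=C)cc(OCC=C)cc1OCC=C
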